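Assumption: the SMILES is read as (2S)-5-hydroxy-7-(prenyloxy)-8-prenylflavanone, and ethyl (3S)-3-hydroxy-3-phenylpropanoate is bought at ≥98% ee. Flavanone numbering (O1, C2, C3, C4, C4a, C5–C8, C8a) is used throughout.

## Retrosynthetic overview

1. Target 15 ⇐ 5,7-bis-O-prenyl flavanone 13: the 5-O-prenyl group is moved to C8 by a Eu(III)-catalysed Claisen–Cope shift (no ring is made).
2. 13 ⇐ (S)-pinocembrin 10 by double Mitsunobu O-prenylation.
3. 10 ⇐ acyclic hydroxy-diketo-dioxinone 7 in one flask: ring C first (cyclodehydration onto the C8a ketone, C2–O bond kept), then ring A (dioxinone → acylketene → 6π closure and aromatisation).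
4. 7 ⇐ dianion of keto-dioxinone 6 (from 4 + 5) + Weinreb amide 3 (from 1, which brings C2 and the phenyl ring).

## Route

Step 1
Reactants: 1 ethyl (3S)-3-hydroxy-3-phenylpropanoate; 2 N,O-dimethylhydroxylamine hydrochloride
Product: 3 (3S)-3-hydroxy-N-methoxy-N-methyl-3-phenylpropanamide
Conditions: MeNHOMe·HCl (1.6 equiv), iPrMgCl (4.2 equiv), THF, −20 → 0 °C
Reagents that add atoms: N,O-dimethylhydroxylamine hydrochloride (2), CNOC.Cl
Why: Ester aminolysis by the chloromagnesium amide of MeNHOMe (Weinreb amide formation) runs at low temperature on the magnesium alkoxide of the free β-hydroxy ester, and the carbinol centre is not touched.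

Step 2
Reactants: 4 2,2,6-trimethyl-4H-1,3-dioxin-4-one; 5 acetyl chloride
Product: 6 2,2-dimethyl-6-(2-oxopropyl)-4H-1,3-dioxin-4-one
Conditions: LiHMDS, THF, −78 °C; then AcCl (0.5 equiv), −78 → 0 °C
Reagents that add atoms: acetyl chloride (5), CC(=O)Cl
Why: γ-Deprotonation gives the lithium dienolate, which is C-acylated at the γ-carbon (vinylogous Claisen-type acylation); half an equivalent of AcCl is used because 6 is more acidic than 4 and quenches a second enolate.

Step 3
Reactants: 3 (3S)-3-hydroxy-N-methoxy-N-methyl-3-phenylpropanamide; 6 2,2-dimethyl-6-(2-oxopropyl)-4H-1,3-dioxin-4-one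
Product: 7 6-[(6S)-6-hydroxy-2,4-dioxo-6-phenylhexyl]-2,2-dimethyl-4H-1,3-dioxin-4-one (used crude)
Conditions: 6 (3 equiv), LDA (5.9 equiv), THF, −78 °C; then 3, −78 → −40 °C; aq NH4Cl (pH 5)
Reagents that add atoms: none
Why: In this crossed Claisen condensation the terminal carbanion of the keto-dioxinone dianion adds to the Weinreb amide (one equivalent of dianion is spent on the hydroxyl), the chelated tetrahedral intermediate prevents over-addition, and the stereocentre is untouched.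

Step 4
Reactants: 7 6-[(6S)-6-hydroxy-2,4-dioxo-6-phenylhexyl]-2,2-dimethyl-4H-1,3-dioxin-4-one
Product: 10 (2S)-5,7-dihydroxy-2-phenyl-2,3-dihydro-4H-chromen-4-one ((S)-pinocembrin), via dihydropyranone 8 (not isolated), via acylketene 9 (not isolated)
Conditions: CSA (5 mol %), 4 Å MS, PhMe, 23 °C, 2 h; then dilute to 5 mM, 110 °C, 1 h
Reagents that add atoms: none
Why: Proposed new method: acid-catalysed hemiketalisation and dehydration of the δ-hydroxy-β-diketone closes ring C on the C8a carbonyl without breaking the C2–O bond (so S is retained and the C8a oxygen can no longer form a 2-pyrone), then thermal retro-[4+2] loss of acetone gives acylketene 9, whose C7 enol is a dienylketene that closes the C4a–C5 bond by 6π-electrocyclisation (equivalently C-acylation of the vinylogous-ester α-carbon) and tautomerises to the phloroglucinol ring A; the closest known reactions are the cyclodehydration of β-diketone aldol adducts to 2,3-dihydro-4H-pyran-4-ones, the ketene generation–aromatisation of diketo-dioxinones to resorcylates and the dienylketene ring closure of the Danheiser benzannulation.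

Step 5
Reactants: 10 (2S)-5,7-dihydroxy-2-phenyl-2,3-dihydro-4H-chromen-4-one; 11 3-methylbut-2-en-1-ol (prenol)
Product: 13 (2S)-5,7-bis[(3-methylbut-2-en-1-yl)oxy]-2-phenyl-2,3-dihydro-4H-chromen-4-one, via 7-O-prenyl ether 12 (not isolated)
Conditions: prenol (3 equiv), PPh3 (3 equiv), DIAD (3 equiv), THF, 0 → 23 °C
Reagents that add atoms: 3-methylbut-2-en-1-ol (11), CC(C)=CCO
Why: Mitsunobu etherification alkylates the acidic 7-OH first and then the chelated 5-OH under non-basic conditions, so the base-labile flavanone (retro-oxa-Michael opening) and C2 are not disturbed.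

Step 6
Reactants: 13 (2S)-5,7-bis[(3-methylbut-2-en-1-yl)oxy]-2-phenyl-2,3-dihydro-4H-chromen-4-one
Product: 15 (2S)-5-hydroxy-8-(3-methylbut-2-en-1-yl)-7-[(3-methylbut-2-en-1-yl)oxy]-2-phenyl-2,3-dihydro-4H-chromen-4-one (target), via ortho-Claisen dienone 14 (not isolated)
Conditions: Eu(fod)3 (10 mol %), NaHCO3, PhCl, 85 °C
Reagents that add atoms: none
Why: Eu(III) chelation of the C4 carbonyl and the 5-O-prenyl oxygen triggers an aromatic Claisen rearrangement to C6 followed by a Cope rearrangement to C8 (para-Claisen–Cope) and tautomerisation to the hydrogen-bonded 5-OH, while the unchelated 7-O-prenyl ether is inert at 85 °C and C2 is not involved.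

## Compound list

1 | ethyl (3S)-3-hydroxy-3-phenylpropanoate | CCOC(=O)C[C@H](O)c1ccccc1 | starting material
2 | N,O-dimethylhydroxylamine hydrochloride | CNOC.Cl | starting material
3 | (3S)-3-hydroxy-N-methoxy-N-methyl-3-phenylpropanamide | CON(C)C(=O)C[C@H](O)c1ccccc1 | intermediate
4 | 2,2,6-trimethyl-4H-1,3-dioxin-4-one | CC1=CC(=O)OC(C)(C)O1 | starting material
5 | acetyl chloride | CC(=O)Cl | starting material
6 | 2,2-dimethyl-6-(2-oxopropyl)-4H-1,3-dioxin-4-one | CC(=O)CC1=CC(=O)OC(C)(C)O1 | intermediate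
7 | 6-[(6S)-6-hydroxy-2,4-dioxo-6-phenylhexyl]-2,2-dimethyl-4H-1,3-dioxin-4-one | CC1(C)OC(=O)C=C(CC(=O)CC(=O)C[C@H](O)c2ccccc2)O1 | intermediate
8 | 2,2-dimethyl-6-{[(2S)-4-oxo-2-phenyl-3,4-dihydro-2H-pyran-6-yl]methyl}-4H-1,3-dioxin-4-one | CC1(C)OC(=O)C=C(CC2=CC(=O)C[C@@H](c3ccccc3)O2)O1 | intermediate
9 | 3-oxo-4-[(2S)-4-oxo-2-phenyl-3,4-dihydro-2H-pyran-6-yl]but-1-en-1-one (acylketene) | O=C=CC(=O)CC1=CC(=O)C[C@@H](c2ccccc2)O1 | intermediate
10 | (2S)-5,7-dihydroxy-2-phenyl-2,3-dihydro-4H-chromen-4-one ((S)-pinocembrin) | O=C1C[C@@H](c2ccccc2)Oc2cc(O)cc(O)c21 | intermediate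
11 | 3-methylbut-2-en-1-ol (prenol) | CC(C)=CCO | starting material
12 | (2S)-5-hydroxy-7-[(3-methylbut-2-en-1-yl)oxy]-2-phenyl-2,3-dihydro-4H-chromen-4-one | CC(C)=CCOc1cc(O)c2c(c1)O[C@H](c1ccccc1)CC2=O | intermediate
13 | (2S)-5,7-bis[(3-methylbut-2-en-1-yl)oxy]-2-phenyl-2,3-dihydro-4H-chromen-4-one | CC(C)=CCOc1cc(OCC=C(C)C)c2c(c1)O[C@H](c1ccccc1)CC2=O | intermediate
14 | (2S)-6-(2-methylbut-3-en-2-yl)-7-[(3-methylbut-2-en-1-yl)oxy]-2-phenyl-2,3-dihydro-4H-chromene-4,5(6H)-dione (C6 epimers) | C=CC(C)(C)C1C(OCC=C(C)C)=CC2=C(C1=O)C(=O)C[C@@H](c1ccccc1)O2 | intermediate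
15 | (2S)-5-hydroxy-8-(3-methylbut-2-en-1-yl)-7-[(3-methylbut-2-en-1-yl)oxy]-2-phenyl-2,3-dihydro-4H-chromen-4-one | CC(C)=CCOc1cc(O)c2c(c1CC=C(C)C)O[C@H](c1ccccc1)CC2=O | target

## Step count and risk

Total steps: 6. Longest linear sequence: 5 (steps 1, 3, 4, 5, 6 from compound 1; step 2 is the side branch).

Three steps most likely to fail:

**Step 4 (one-flask double cyclisation).** The risks are ketene hydration or dimerisation, and a slow ring-A closure. The fallback sets out from 8 and comes back to the route at 10. The sequence is stopped after the room-temperature stage and 8 is isolated. Heating 8 in PhMe/MeOH (110 °C) traps ketene 9 as methyl 3-oxo-4-[(2S)-4-oxo-2-phenyl-3,4-dihydro-2H-pyran-6-yl]butanoate F1. Ring A is then closed separately by an anionic, biomimetic Claisen (Dieckmann-type) condensation of the vinylogous dienolate onto the ester with Mg(OMe)2 in MeOH at 23 °C, giving 10. The ee must be checked, because base can open the β-alkoxy ketone.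

**Step 6 (Claisen–Cope regiochemistry).** The risks are arrest at the 6-(1,1-dimethylallyl) isomer or involvement of the 7-O-prenyl group. The fallback sets out from 6 and comes back to the route at 15; it places the C-prenyl group on the chain before any ring exists.
- 6 is C-alkylated at its doubly activated methylene (prenyl bromide, K2CO3, acetone) to give 2,2-dimethyl-6-(6-methyl-2-oxohept-5-en-3-yl)-4H-1,3-dioxin-4-one F2.
- The dianion of F2 is acylated with 3 as in step 3 to give 6-[(6S)-6-hydroxy-1-(3-methylbut-2-en-1-yl)-2,4-dioxo-6-phenylhexyl]-2,2-dimethyl-4H-1,3-dioxin-4-one F3.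
- Under the step 4 conditions (acid removed by filtration through basic alumina before heating, to spare the prenyl alkene) F3 passes through 2,2-dimethyl-6-{4-methyl-1-[(2S)-4-oxo-2-phenyl-3,4-dihydro-2H-pyran-6-yl]pent-3-en-1-yl}-4H-1,3-dioxin-4-one F4 and the acylketene 7-methyl-3-oxo-4-[(2S)-4-oxo-2-phenyl-3,4-dihydro-2H-pyran-6-yl]octa-1,6-dien-1-one F5, neither isolated.
- The product is (2S)-5,7-dihydroxy-8-(3-methylbut-2-en-1-yl)-2-phenyl-2,3-dihydro-4H-chromen-4-one F6, whose C8 regiochemistry is fixed by the chain position.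
- Selective Mitsunobu 7-O-prenylation of F6 with 11 (1.1 equiv, PPh3, DIAD, THF) gives 15.

**Step 3 (Claisen condensation with a free hydroxyl; labile product).** The fallback sets out from 3 and comes back to the route at 7; it builds the same C–C bond by aldol addition and oxidation.
- 3 is silylated (TESCl, imidazole, CH2Cl2) to (3S)-N-methoxy-N-methyl-3-phenyl-3-[(triethylsilyl)oxy]propanamide F7.
- F7 is reduced (DIBAL-H, THF, −78 °C) to (3S)-3-phenyl-3-[(triethylsilyl)oxy]propanal F8.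
- The dianion of 6 adds to F8 to give 6-[(6S)-4-hydroxy-2-oxo-6-phenyl-6-[(triethylsilyl)oxy]hexyl]-2,2-dimethyl-4H-1,3-dioxin-4-one F9.
- Dess–Martin oxidation gives 6-[(6S)-2,4-dioxo-6-phenyl-6-[(triethylsilyl)oxy]hexyl]-2,2-dimethyl-4H-1,3-dioxin-4-one F10.
- HF·pyridine in MeCN at 0 °C releases 7.

## Further compounds

F1 | step 4 | methyl 3-oxo-4-[(2S)-4-oxo-2-phenyl-3,4-dihydro-2H-pyran-6-yl]butanoate | COC(=O)CC(=O)CC1=CC(=O)C[C@@H](c2ccccc2)O1
F2 | step 6 | 2,2-dimethyl-6-(6-methyl-2-oxohept-5-en-3-yl)-4H-1,3-dioxin-4-one (racemic) | CC(=O)C(CC=C(C)C)C1=CC(=O)OC(C)(C)O1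
F3 | step 6 | 6-[(6S)-6-hydroxy-1-(3-methylbut-2-en-1-yl)-2,4-dioxo-6-phenylhexyl]-2,2-dimethyl-4H-1,3-dioxin-4-one (C1' epimers) | CC(C)=CCC(C(=O)CC(=O)C[C@H](O)c1ccccc1)C1=CC(=O)OC(C)(C)O1
F4 | step 6 | 2,2-dimethyl-6-{4-methyl-1-[(2S)-4-oxo-2-phenyl-3,4-dihydro-2H-pyran-6-yl]pent-3-en-1-yl}-4H-1,3-dioxin-4-one | CC(C)=CCC(C1=CC(=O)C[C@@H](c2ccccc2)O1)C1=CC(=O)OC(C)(C)O1
F5 | step 6 | 7-methyl-3-oxo-4-[(2S)-4-oxo-2-phenyl-3,4-dihydro-2H-pyran-6-yl]octa-1,6-dien-1-one (acylketene) | CC(C)=CCC(C(=O)C=C=O)C1=CC(=O)C[C@@H](c2ccccc2)O1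
F6 | step 6 | (2S)-5,7-dihydroxy-8-(3-methylbut-2-en-1-yl)-2-phenyl-2,3-dihydro-4H-chromen-4-one | CC(C)=CCc1c(O)cc(O)c2c1O[C@H](c1ccccc1)CC2=O
F7 | step 3 | (3S)-N-methoxy-N-methyl-3-phenyl-3-[(triethylsilyl)oxy]propanamide | CON(C)C(=O)C[C@H](O[Si](CC)(CC)CC)c1ccccc1
F8 | step 3 | (3S)-3-phenyl-3-[(triethylsilyl)oxy]propanal | O=CC[C@H](O[Si](CC)(CC)CC)c1ccccc1
F9 | step 3 | 6-[(6S)-4-hydroxy-2-oxo-6-phenyl-6-[(triethylsilyl)oxy]hexyl]-2,2-dimethyl-4H-1,3-dioxin-4-one (C4' epimers) | CC1(C)OC(=O)C=C(CC(=O)CC(O)C[C@H](O[Si](CC)(CC)CC)c2ccccc2)O1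
F10 | step 3 | 6-[(6S)-2,4-dioxo-6-phenyl-6-[(triethylsilyl)oxy]hexyl]-2,2-dimethyl-4H-1,3-dioxin-4-one | CC1(C)OC(=O)C=C(CC(=O)CC(=O)C[C@H](O[Si](CC)(CC)CC)c2ccccc2)O1
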